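## Retrosynthetic overview
1. The enone comes last, by C15 allylic oxidation of a 16-ene. The 11-OH comes from hydride addition to an 11-ketone, and ring D from a 5-exo vinyl-radical closure (C16–C13) onto a C11 enone.
2. Rings B (δ-lactone) and C form together in an ester-tethered intramolecular Diels–Alder reaction: 2-silyloxydiene C9=C11–C12=C13 plus the 2-(2-bromoallyl)acrylate C8=C14 hung on the C20 oxygen.
3. The C10 quaternary centre comes from β-face alkylation of an aldehyde (CHO = C20). The diene carbons come from a butynyl pivalate through a gold [3,3] acyloxy shift.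
4. Ring A with C4/C5 comes from a two-directional, ester-tethered Diels–Alder reaction of citraconate on a C2-symmetric tetraenediol made from D-tartrate. The carbinol carbons become C20 after translactonisation and glycol cleavage.
5. Ring order: A (with the γ-lactone), then B and C together, then D.

Assumption: ent-kaurane numbers of the target are used throughout (α: C19, C20, C6, C14, 11-OH; β: 18-Me, H5, H9, C9 on C10, the C15–C16 bridge). C10 (ring-fusion) epimers from step 3 are carried together because C10 is planarised in step 8; the endo isomer is drawn.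

## Route

Step 1
Reactants: 1 dimethyl 2,3-O-isopropylidene-D-tartrate; 2 diethyl allylphosphonate
Product: 4 (4R,5R)-4,5-bis[(1E)-buta-1,3-dienyl]-2,2-dimethyl-1,3-dioxolane, via (4S,5S)-dioxolane-4,5-dicarbaldehyde 3 (not isolated)
Conditions: DIBAL-H (2.1 equiv), PhMe, −78 °C, Rochelle work-up, crude; then 2, n-BuLi, THF–HMPA, −78 °C → rt
Reagents that add atoms: diethyl allylphosphonate (2), C=CCP(=O)(OCC)OCC
Why: Half-reduction of both esters and Horner–Wadsworth–Emmons olefination with the HMPA-solvated allylphosphonate anion give terminal (E)-dienes, and the two purchased carbinol centres are not touched at low temperature.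

Step 2
Reactants: 4 bis-diene acetonide
Product: 5 (3E,5R,6R,7E)-deca-1,3,7,9-tetraene-5,6-diol
Conditions: AcOH–H2O 4:1, 40 °C
Reagents that add atoms: none
Why: Mild acetal hydrolysis of the strained trans-dioxolane breaks only the ketal C–O bonds, so both carbinol configurations are kept.

Step 3
Reactants: 5 tetraenediol; 6 citraconic anhydride (2.4 equiv)
Product: 8 C2-symmetric bis(cyclohexene γ-lactone) diacid (each half: C1=C2, 4β-Me, 4α-CO2H = C19, 5β-H, lactone C6(=O)–O–C20, halves joined C20–C20′), via bis[(Z)-3-carboxybut-2-enoate] 7 (not isolated)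
Conditions: 6, Et3N, DMAP (cat.), CH2Cl2, 0 °C → rt; 1 M HCl wash, solvent swap; PhMe (0.01 M), BHT, 130 °C, sealed tube
Reagents that add atoms: citraconic anhydride (6), CC1=CC(=O)OC1=O
Why: Alcoholysis opens the anhydride at the less hindered C=O (next to CH), so the tether fixes the C5–C10/C4–C3 regiochemistry of the type-1 intramolecular Diels–Alder reaction; each carbinol puts its large substituent anti to the dienophile with C–O inside (endo) or outside (exo), and both modes give the same C4 (quaternary) and C5 configuration.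

Step 4
Reactants: 8 bis-adduct diacid
Product: 9 tetrahydro diacid (C1–C2 saturated in both halves)
Conditions: H2 (1 atm), 10 % Pd/C, EtOAc, rt
Reagents that add atoms: none
Why: Catalytic hydrogenation removes the only C=C bonds before borane and all later alkene chemistry, and no stereocentre is formed.

Step 5
Reactants: 9 saturated diacid
Product: 11 C2-symmetric 20,20′-diol bis(C19–O–C6 γ-lactone), via bis(19-hydroxymethyl) bis(C20–O–C6 lactone) 10 (not isolated)
Conditions: BH3·SMe2, THF, 0 °C → rt; MeOH; then CSA (10 mol %), CH2Cl2, rt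
Reagents that add atoms: none
Why: Borane reduces the carboxylic acids in the presence of the lactones, and acid-catalysed translactonisation moves the C6 acyl group to the cis primary 19-OH (Thorpe–Ingold-favoured lactone on quaternary C4), which frees the hindered secondary glycol without touching a stereocentre.

Step 6
Reactants: 11 diol bis-lactone
Product: 12 (3aR,7S,7aS)-3a-methyl-1-oxo-octahydroisobenzofuran-7-carbaldehyde (2 equiv; cis-lactone, CHO = C20 on C10)
Conditions: Pb(OAc)4, CH2Cl2, 0 °C
Reagents that add atoms: none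
Why: Criegee glycol cleavage removes the two sacrificial tartrate centres and delivers both halves as the same aldehyde.

Step 7
Reactants: 13 4-chlorobut-2-yn-1-ol
Product: 14 4-chlorobut-2-yn-1-yl pivalate
Conditions: PivCl, Et3N, DMAP (cat.), CH2Cl2, 0 °C
Reagents that add atoms: pivaloyl chloride, CC(C)(C)C(=O)Cl
Why: This is a simple O-acylation, and the pivalate later serves as the migrating group.

Step 8
Reactants: 12 aldehyde lactone; 14 chlorobutynyl pivalate
Product: 15 C10-quaternary aldehyde (10α-CHO = C20; 10β-CH2C≡CCH2OPiv = C9, C11–C13)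
Conditions: KOt-Bu (1.05 equiv), THF, −78 → −20 °C; then 14
Reagents that add atoms: 4-chlorobut-2-yn-1-yl pivalate (14), CC(C)(C)C(=O)OCC#CCCl
Why: SN2 C-alkylation of the α-branched aldehyde enolate (far more acidic than the lactone) occurs equatorially from the β face, anti to the axial C19 methylene of the cis-lactone, and this sets C10.

Step 9
Reactants: 15 quaternary aldehyde
Product: 16 neopentyl alcohol (C20–OH)
Conditions: NaBH4, MeOH–CH2Cl2, −40 °C; AcOH quench
Reagents that add atoms: none
Why: Chemoselective 1,2-reduction of the aldehyde, with a cold acidic quench so that no free alkoxide can translactonise onto C6.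

Step 10
Reactants: 17 triethyl phosphonoacetate; 18 2,3-dibromopropene
Product: 19 ethyl 4-bromo-2-(diethoxyphosphoryl)pent-4-enoate
Conditions: NaH, THF, 0 °C → rt
Reagents that add atoms: 2,3-dibromopropene (18), C=C(Br)CBr
Why: The stabilised phosphonate carbanion displaces only the allylic bromide (SN2).

Step 11
Reactants: 19 alkylated phosphonate
Product: 20 ethyl 4-bromo-2-methylidenepent-4-enoate
Conditions: 37 % aq. HCHO, K2CO3, rt → 40 °C
Reagents that add atoms: formaldehyde, C=O
Why: Horner–Wadsworth–Emmons methylenation gives the 2-substituted acrylate.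

Step 12
Reactants: 20 ethyl ester
Product: 21 4-bromo-2-methylidenepent-4-enoic acid
Conditions: LiOH, THF–H2O, rt; 1 M HCl
Reagents that add atoms: lithium hydroxide, [Li+].[OH-]
Why: Saponification proceeds cleanly, and the vinyl bromide and acrylate survive cold hydroxide.

Step 13
Reactants: 16 neopentyl alcohol; 21 acid
Product: 22 C20 2-(2-bromoallyl)acrylate ester
Conditions: DIC, DMAP, CH2Cl2, 0 °C → rt
Reagents that add atoms: acid 21, OC(=O)C(=C)CC(Br)=C
Why: Steglich esterification works under non-alkoxide conditions, locks the C20 oxygen and installs C7, C8 and C14–C17.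

Step 14
Reactants: 22 alkynyl pivalate ester
Product: 24 vinyl ketone (C9H2–C11(=O)–C12H=C13H2), via allenyl pivalate 23 (not isolated)
Conditions: Ph3PAuNTf2 (3 mol %), wet butan-2-one, 40 °C
Reagents that add atoms: none
Why: A gold-catalysed [3,3]-sigmatropic 1,3-acyloxy shift puts the oxygen on C11, and hydrolysis of the allenyl ester gives the enone (Meyer–Schuster-type outcome); the electron-poor alkenes and the vinyl bromide are inert to Au(I).

Step 15
Reactants: 24 vinyl ketone
Product: 26 Diels–Alder adduct (rings A, B, C; cis B/C fusion; C11(OTBS)=C12; 8β-CH2C(Br)=CH2; 9β-H), via (Z)-2-silyloxydiene 25 (not isolated)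
Conditions: TBSOTf, Et3N, PhMe, −20 → 0 °C; filter (Celite), dilute to 5 mM, BHT, 170 °C, sealed tube
Reagents that add atoms: TBSOTf, CC(C)(C)[Si](C)(C)OS(=O)(=O)C(F)(F)F
Why: Soft enolisation gives the (Z)-enol silane (C10 "outside"), and the type-1 intramolecular Diels–Alder reaction with the tether carbonyl endo and the bromoallyl group exo gives the cis fusion, with stacking on the side of C1H2 away from the bulky C5; this sets C8 and C9.

Step 16
Reactants: 26 silyl enol ether
Product: 27 enone (C11=O, C12=C13)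
Conditions: Pd(OAc)2 (1.1 equiv), MeCN, rt
Reagents that add atoms: none
Why: In the Saegusa–Ito oxidation the C12 palladium enolate can β-eliminate only towards C13.

Step 17
Reactants: 27 bromo enone
Product: 28 bicyclo[3.2.1]octane 11-ketone with the 16(17)-exomethylene
Conditions: n-Bu3SnH, AIBN (cat.), PhH, 80 °C, syringe pump
Reagents that add atoms: none
Why: The C16 vinyl radical closes 5-exo-trig onto the enone β-carbon, and the one-carbon C14 link allows only the cis (bridged) mode; this sets C13.

Step 18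
Reactants: 28 11-ketone
Product: 29 11α-alcohol
Conditions: NaBH4, MeOH–CH2Cl2, −20 °C
Reagents that add atoms: none
Why: The α face is blocked by the axial spiro C10, so hydride enters from the β face and gives the equatorial 11α-OH, which is also the thermodynamic epimer; the lactones survive.

Step 19
Reactants: 29 11α-alcohol
Product: 30 11α,15-diol (15-OH exo, syn to C14)
Conditions: SeO2 (cat.), t-BuOOH, CH2Cl2, rt
Reagents that add atoms: tert-butyl hydroperoxide, CC(C)(C)OO
Why: Allylic hydroxylation (ene reaction, then [2,3]-sigmatropic shift) can occur only at C15 because C13 is a bridgehead, and it takes place on the open exo face.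

Step 20
Reactants: 30 diol
Product: 31 ludongnin A
Conditions: MnO2, CH2Cl2, rt
Reagents that add atoms: none
Why: MnO2 oxidises only the allylic 15-OH, so the saturated 11α-OH is left in place and the α-methylene ketone is unveiled last.

## Compound list
1 | dimethyl (4S,5S)-2,2-dimethyl-1,3-dioxolane-4,5-dicarboxylate | COC(=O)[C@H]1OC(C)(C)O[C@@H]1C(=O)OC | starting material
2 | diethyl allylphosphonate | C=CCP(=O)(OCC)OCC | starting material
3 | (4S,5S)-2,2-dimethyl-1,3-dioxolane-4,5-dicarbaldehyde | O=C[C@H]1OC(C)(C)O[C@@H]1C=O | intermediate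
4 | (4R,5R)-bis[(E)-butadienyl] acetonide | C=C/C=C/[C@H]1OC(C)(C)O[C@@H]1/C=C/C=C | intermediate
5 | (3E,5R,6R,7E)-deca-1,3,7,9-tetraene-5,6-diol | C=C/C=C/[C@@H](O)[C@H](O)/C=C/C=C | intermediate
6 | citraconic anhydride | CC1=CC(=O)OC1=O | starting material
7 | bis(hydrogen citraconate) of 5 | C=C/C=C/[C@@H](OC(=O)/C=C(/C)C(O)=O)[C@H](OC(=O)/C=C(/C)C(O)=O)/C=C/C=C | intermediate
8 | bis Diels–Alder adduct diacid | OC(=O)[C@]1(C)CC=C[C@H]2[C@@H]1C(=O)O[C@H]2[C@@H]1OC(=O)[C@H]2[C@@H]1C=CC[C@@]2(C)C(O)=O | intermediate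
9 | saturated diacid | OC(=O)[C@]1(C)CCC[C@H]2[C@@H]1C(=O)O[C@H]2[C@@H]1OC(=O)[C@H]2[C@@H]1CCC[C@@]2(C)C(O)=O | intermediate
10 | bis(19-hydroxymethyl) bis(C20-lactone) | OC[C@]1(C)CCC[C@H]2[C@@H]1C(=O)O[C@H]2[C@@H]1OC(=O)[C@H]2[C@@H]1CCC[C@@]2(C)CO | intermediate
11 | 20,20′-diol bis(C19-lactone) | O=C1OC[C@]2(C)CCC[C@@H]([C@H]12)[C@@H](O)[C@H](O)[C@H]1CCC[C@@]2(C)COC(=O)[C@H]21 | intermediate
12 | aldehyde lactone | O=C[C@H]1CCC[C@@]2(C)COC(=O)[C@H]21 | intermediate
13 | 4-chlorobut-2-yn-1-ol | OCC#CCCl | starting material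
14 | 4-chlorobut-2-yn-1-yl pivalate | CC(C)(C)C(=O)OCC#CCCl | intermediate
15 | C10-quaternary aldehyde | O=C[C@@]1(CC#CCOC(=O)C(C)(C)C)CCC[C@@]2(C)COC(=O)[C@H]21 | intermediate
16 | C20 alcohol | OC[C@@]1(CC#CCOC(=O)C(C)(C)C)CCC[C@@]2(C)COC(=O)[C@H]21 | intermediate
17 | triethyl phosphonoacetate | CCOC(=O)CP(=O)(OCC)OCC | starting material
18 | 2,3-dibromopropene | C=C(Br)CBr | starting material
19 | ethyl 4-bromo-2-(diethoxyphosphoryl)pent-4-enoate | CCOC(=O)C(CC(Br)=C)P(=O)(OCC)OCC | intermediate
20 | ethyl 4-bromo-2-methylidenepent-4-enoate | CCOC(=O)C(=C)CC(Br)=C | intermediate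
21 | 4-bromo-2-methylidenepent-4-enoic acid | OC(=O)C(=C)CC(Br)=C | intermediate
22 | C20 acrylate ester, alkynyl pivalate | C=C(Br)CC(=C)C(=O)OC[C@@]1(CC#CCOC(=O)C(C)(C)C)CCC[C@@]2(C)COC(=O)[C@H]21 | intermediate
23 | allenyl pivalate | C=C(Br)CC(=C)C(=O)OC[C@@]1(CC(OC(=O)C(C)(C)C)=C=C)CCC[C@@]2(C)COC(=O)[C@H]21 | intermediate
24 | vinyl ketone | C=C(Br)CC(=C)C(=O)OC[C@@]1(CC(=O)C=C)CCC[C@@]2(C)COC(=O)[C@H]21 | intermediate
25 | (Z)-2-TBSO-diene | C=C(Br)CC(=C)C(=O)OC[C@@]1(/C=C(/C=C)O[Si](C)(C)C(C)(C)C)CCC[C@@]2(C)COC(=O)[C@H]21 | intermediate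
26 | Diels–Alder adduct (silyl enol ether) | C=C(Br)C[C@]12CCC=C(O[Si](C)(C)C(C)(C)C)[C@H]1[C@@]1(CCC[C@@]3(C)COC(=O)[C@H]31)COC2=O | intermediate
27 | enone | C=C(Br)C[C@]12CC=CC(=O)[C@H]1[C@@]1(CCC[C@@]3(C)COC(=O)[C@H]31)COC2=O | intermediate
28 | 11-ketone, 16-ene | C=C1C[C@]23C[C@H]1CC(=O)[C@H]2[C@@]1(CCC[C@@]4(C)COC(=O)[C@H]41)COC3=O | intermediate
29 | 11α-alcohol | C=C1C[C@]23C[C@H]1C[C@@H](O)[C@H]2[C@@]1(CCC[C@@]4(C)COC(=O)[C@H]41)COC3=O | intermediate
30 | 11α,15-diol | C=C1[C@H](O)[C@]23C[C@H]1C[C@@H](O)[C@H]2[C@@]1(CCC[C@@]4(C)COC(=O)[C@H]41)COC3=O | intermediate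
31 | ludongnin A | C=C1C(=O)[C@]23C[C@H]1C[C@@H](O)[C@H]2[C@@]1(CCC[C@@]2(C)COC(=O)[C@H]21)COC3=O | target

## Step count and risks
Total steps: 20. Longest linear sequence: 16 (steps 1–6, 8, 9, 13–20).

**Step 3 (double acylation and Diels–Alder).** The risks are Z→E isomerisation of the half-ester, reaction with the neighbouring diene, and low rate. The fallback sets out from 4 and drops the tether. Compound 4 is heated with 6 (neat or at 12 kbar) so that the dioxolane centre alone directs the diene face. After the regioisomers are separated this gives the bis-anhydride F1. NaBH4, which attacks the carbonyl next to quaternary C4, gives the bis(cyclohexene lactone) acetonide F2, and hydrogenation gives the saturated acetonide F3. H5IO6 then cleaves the acetonide and the glycol in one operation, and the route is rejoined at 12.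

**Step 8 (quaternary C10).** The risks are O- versus C-alkylation, SN2′ attack and the wrong face. The fallback sets out from 12 and uses a Stork metalloenamine. Condensation with cyclohexylamine gives the aldimine F4. LDA and then 14 give the C-alkylated aldimine F5, and aqueous oxalic acid hydrolyses it, returning to the route at 15.

**Step 15 (electronically mismatched silyloxydiene in an ester tether).** The fallback sets out from 12 and uses an unpolarised diene, with the C11 oxygen brought in afterwards.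
- KOt-Bu and (E)-1,4-dibromobut-2-ene give the bromobutenyl aldehyde F6.
- DBU 1,4-elimination gives the dienal F7, and NaBH4 gives the dienol F8.
- DIC/DMAP with 21 gives the triene ester F9, and thermolysis gives the cyclohexene adduct F10.
- A Schenck ene reaction with singlet oxygen gives the allylic hydroperoxide F11, and Ac2O/pyridine (Kornblum–DeLaMare) dehydrates it, returning to the route at 27.

## Further compounds
F1 | step 3 | bis-anhydride acetonide | CC1(C)O[C@H]([C@H]2C=CC[C@@]3(C)C(=O)OC(=O)[C@@H]23)[C@H](O1)[C@H]1C=CC[C@@]2(C)C(=O)OC(=O)[C@@H]12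
F2 | step 3 | bis(cyclohexene lactone) acetonide | CC1(C)O[C@H]([C@H]2C=CC[C@@]3(C)COC(=O)[C@@H]23)[C@H](O1)[C@H]1C=CC[C@@]2(C)COC(=O)[C@@H]12
F3 | step 3 | saturated bis-lactone acetonide | CC1(C)O[C@H]([C@H]2CCC[C@@]3(C)COC(=O)[C@@H]23)[C@H](O1)[C@H]1CCC[C@@]2(C)COC(=O)[C@@H]12
F4 | step 8 | N-cyclohexyl aldimine of 12 | C(=NC1CCCCC1)[C@H]1CCC[C@@]2(C)COC(=O)[C@H]21
F5 | step 8 | N-cyclohexyl aldimine of 15 | C(=NC1CCCCC1)[C@@]1(CC#CCOC(=O)C(C)(C)C)CCC[C@@]2(C)COC(=O)[C@H]21
F6 | step 15 | bromobutenyl aldehyde | O=C[C@@]1(C/C=C/CBr)CCC[C@@]2(C)COC(=O)[C@H]21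
F7 | step 15 | dienal | O=C[C@@]1(/C=C/C=C)CCC[C@@]2(C)COC(=O)[C@H]21
F8 | step 15 | dienol | OC[C@@]1(/C=C/C=C)CCC[C@@]2(C)COC(=O)[C@H]21
F9 | step 15 | triene ester | C=C(Br)CC(=C)C(=O)OC[C@@]1(/C=C/C=C)CCC[C@@]2(C)COC(=O)[C@H]21
F10 | step 15 | cyclohexene adduct (C11=C12) | C=C(Br)C[C@]12CCC=C[C@H]1[C@@]1(CCC[C@@]3(C)COC(=O)[C@H]31)COC2=O
F11 | step 15 | 11β-hydroperoxide, C12=C13 | C=C(Br)C[C@]12CC=C[C@H](OO)[C@H]1[C@@]1(CCC[C@@]3(C)COC(=O)[C@H]31)COC2=O
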